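## The problem

Chain numbering used throughout: C1 = ArO–CH2, C2 = oxirane CH, C3 = oxirane C(CH3) (methyl = C10), C4 = CH2, C5 = lactone CH–O, C6 = lactone ring CH2, C7 = C(=C9H2), C8 = lactone C=O. Ar is C7 of the 8-methoxycoumarin.

- The target is an open C10 chain tied to the coumarin by an ether oxygen. One end is closed into a trans-2,2,3-trisubstituted oxirane (O, C2, C3). The other end is closed into an α-methylene-γ-butyrolactone ring (O, C5, C6, C7, C8). The two small rings are joined only by the freely rotating C4 methylene, so no ring fusion transmits stereochemistry.
- C2 and C3 (R,R) belong together. They follow from the E geometry of a C2=C3 olefin and from the face that takes up oxygen.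
- C5 (S) stands 1,3-anti to C3 across C4. Neither centre can be trusted to control the other, so two independent, reagent-controlled events are needed.
- C5 is the hard centre because its two carbon neighbours are nearly identical CH2–C(sp2) arms. A C5 ketone would give a catalyst no difference between its faces and would be doubly β,γ-unsaturated. Every conceivable C5 aldehyde is β,γ-unsaturated (or β,γ-epoxy) and drifts into conjugation or eliminates.
- Four groups limit the order of events:
  - the exocyclic acrylate (Michael acceptor, radical trap, prone to polymerise);
  - the oxirane (acid, Lewis acid);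
  - the coumarin lactone (hydroxide, hard nucleophiles);
  - the allylic aryl ether (Pd(0), Lewis acids).
- The enabling feature is the same as the difficulty. Both carbon neighbours of C5 are allylic methylenes: C4 is allylic to C2=C3 (the olefin behind the oxirane) and C6 is allylic to the exocyclic C7=C9 of the lactone ring. Both C–C bonds at C5 are therefore allyl–carbon bonds.
- C5 can thus be introduced as a nucleophile twice, as a carbinol 1,1-dianion equivalent (diborylmethane 6). It never passes through a carbonyl group.

## Retrosynthesis

**13 ⇒ 12.** The two C–O bonds of the oxirane (O–C2, O–C3) are cut first.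
- The oxirane is the most fragile group. It would also sit three atoms from the nucleophilic C5 of the earlier steps, so carrying it through the route is worse than adding it last.
- In 12 the C2=C3 bond is the only electron-rich olefin of three.
- The cut removes two of the three stereocentres and replaces them with one E double bond.
- The forward reaction must choose one olefin and one face under reagent control (Shi epoxidation), independently of remote C5, in a medium both lactones survive.

**12 ⇒ 10 (through 11).** The acyl bond O–C8 is cut, and the C5–O bond is exchanged for a C5–B bond.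
- The neighbouring option, C5–O from reduction of a C5 ketone, fails on the pseudo-symmetry named above.
- A secondary boronic ester is a configurationally stable, non-basic placeholder for OH. Unlike OH, it is installed by C–C bond formation with C5 as the nucleophile.
- The forward reaction needs only a stereoretentive C–B oxidation, after which hydroxy ester 11 closes the lactone.

**10 ⇒ 8 + 9 (key cut, C5–C6).**
- The bond is the same one as in the classical allylation, but the polarity is inverted. C5 is the nucleophile (one boryl group of 8 is spent) and the commercial acrylate 9 is the electrophile.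
- The cut delivers C6, C7, C8 and C9 in the final oxidation state and creates C5 as a stereocentre in one operation.
- The precursor 8 is achiral, because C5 carries two identical boryl groups.
- The enantioselective, copper-mediated event is placed on this bond, not on C4–C5, because both allyl termini of 9 are CH2 groups. The SN2′ preference of copper therefore has no regiochemical consequence here.
- The forward reaction must distinguish the two enantiotopic boryl groups and stop after one allylation.

**8 ⇒ 5 + 6 (through 7, C4–C5).**
- The unsymmetrical arm must be attached at its α-carbon. A copper-free SN2 reaction of the boron-stabilised carbanion 7 with the primary allylic bromide 5 does this.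
- No stereocentre is formed.
- Compound 6 is purchased, and 5 already holds C1–C4, C10, the E olefin and the coumarin.
- The forward reaction must be faster at the allylic bromide than at the coumarin lactone.

**5 ⇒ 4 ⇒ 3 ⇒ 1 + 2.**
- The C4–Br bond goes back to C4–OH (4), and that to a C4–H bond of the prenyl ether 3. The ether bond O–C1 is cut last, to phenol 1 and prenyl bromide 2.
- Allylic oxidation of a prenyl group gives the E-configured C4 alcohol by its own mechanism. The olefin geometry, and with it the trans relation in the oxirane, therefore comes from a C5 commodity without any olefination or carbometalation.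
- The coumarin also serves as the protecting group of O–C1.

## Roads not taken

**Alternative 1:** (the most obvious one) Cut C5–C6 with normal polarity, after cutting the ether O–C1 and the oxirane in the usual way.
- Forward route: a six-carbon E chain is built by methylalumination of a protected butynol. It is then epoxidised (Sharpless epoxidation), joined to 1 (Mitsunobu reaction), deprotected and oxidised to the epoxy aldehyde A1.
- Key step: asymmetric 2-(alkoxycarbonyl)allylation and lactonisation of A1 with the allylmetal from 9.
- Why the chosen plan is better:
  - A1 has an oxirane C–O bond β to an enolisable aldehyde and is set up for eliminative ring opening.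
  - Its C5 face selectivity must be forced by a reagent against an unknown 1,3-bias.
  - The chain needs a protecting group and a redox adjustment at C5.
  - The route is no shorter.
  - The chosen plan never has a carbonyl at C5 and needs no protecting group.

**Alternative 2:** Cut C3–C4… no: cut C4–C3(sp) and C6–C7(sp), with C4–C5–C6 taken from the chiral pool.
- Forward route: (S)-epichlorohydrin A2 is opened at both CH2 termini by two acetylides to give the monosilylated diynol A3.
- Key steps: zirconium-catalysed methylalumination with hydroxymethylation of the free alkyne, and palladium-catalysed cyclocarbonylation of the other alkyne.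
- The idea uses the same latent symmetry about C5, but it costs more:
  - The chirality of A3 rests only on one silyl cap, and its loss gives an achiral diyne.
  - The epoxide stage between the two openings has acidic propargylic hydrogens beside the oxirane and tends to open by elimination.
  - The organoaluminium step tolerates neither lactone. Pd/CO conditions threaten an allylic aryl ether or allylic alcohol. The order of events and extra protection are therefore forced.
  - The count rises to about nine steps.

**Alternative 3:** Cut C3–C4 (sp2–sp3) between a chiral-pool lactone and the coumarin half.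
- Key step: nickel-catalysed reductive cross-electrophile coupling of the iodolactone A4 with the vinyl iodide A5.
- The union is convergent and sits at the future quaternary carbon, but the mechanism speaks against it:
  - A C4 radical is generated next to the best radical trap in the molecule (C7=C9).
  - Two-electron metalation at C4 expels the β-carboxylate, which is the reverse of halolactonisation.
  - Masking the methylene group calls for a strong-base methylenation later, in the presence of the coumarin.
  - A5 needs a regiocontrolled hydrometalation of an internal alkyne, and A4 needs several steps from the pool.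

Key step: step 5

Assumption: coumarin 1 (daphnetin 8-methyl ether) is taken as a catalogue compound, and in step 5 the antipode of the phosphoramidite ligand is taken that leads to (R)-10, both antipodes being accessible from the two enantiomers of the parent biaryl diol.

## Steps

Step 1
Reactants: 1 7-hydroxy-8-methoxycoumarin; 2 prenyl bromide (1-bromo-3-methylbut-2-ene)
Product: 3 8-methoxy-7-(3-methylbut-2-enyloxy)coumarin
Conditions: K2CO3, acetone, reflux
Reagents that add atoms: none
Why: Williamson ether synthesis: the 7-OH is the only acidic site of 1 and its phenoxide displaces the primary allylic bromide of 2 by SN2; carbonate in acetone is too weak to open the coumarin lactone.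

Step 2
Reactants: 3 8-methoxy-7-(3-methylbut-2-enyloxy)coumarin
Product: 4 (E)-7-[(4-hydroxy-3-methylbut-2-en-1-yl)oxy]-8-methoxycoumarin
Conditions: SeO2 (cat.), t-BuOOH, CH2Cl2, 0 °C to rt
Reagents that add atoms: tert-butyl hydroperoxide, CC(C)(C)OO (oxygen atom, passed on by the catalytic SeO2, O=[Se]=O)
Why: Riley allylic oxidation (ene reaction, then [2,3]-sigmatropic shift) attacks the more substituted olefin terminus and only the methyl group trans to C1, so the E geometry of C2=C3 (C4 trans to C1, C10 cis to C1) is fixed here. Catalytic SeO2 with t-BuOOH should hold the oxidation mainly at the alcohol level and leaves the electron-poor coumarin double bond alone.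

Step 3
Reactants: 4 (E)-7-[(4-hydroxy-3-methylbut-2-en-1-yl)oxy]-8-methoxycoumarin
Product: 5 (E)-7-[(4-bromo-3-methylbut-2-en-1-yl)oxy]-8-methoxycoumarin
Conditions: CBr4, PPh3, CH2Cl2, 0 °C
Reagents that add atoms: carbon tetrabromide, BrC(Br)(Br)Br
Why: Appel reaction: bromide displaces the alkoxyphosphonium group at the primary allylic carbon under neutral, cold conditions, so neither allylic transposition nor E/Z drift is expected; the ether and the coumarin are inert.

Step 4
Reactants: 5 (E)-7-[(4-bromo-3-methylbut-2-en-1-yl)oxy]-8-methoxycoumarin; 6 bis(pinacolatoboryl)methane
Product: 8 (E)-8-methoxy-7-{[3-methyl-5,5-bis(4,4,5,5-tetramethyl-1,3,2-dioxaborolan-2-yl)pent-2-en-1-yl]oxy}coumarin, via lithiated diborylmethane 7 (not isolated)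
Conditions: 6, LiTMP (from TMPH, n-BuLi), THF, 0 °C; then added to 5, THF, −78 to 0 °C
Reagents that add atoms: none
Why: Alkylation of a carbanion stabilised by two empty boron p orbitals: the hindered amide deprotonates 6 without attacking boron, and 7 displaces the primary allylic bromide by SN2 at C4. At −78 °C, with inverse addition (7 never in excess), this should outrun addition to the conjugated aryl lactone. No stereocentre arises because C5 carries two identical boryl groups.

Step 5
Reactants: 8 (E)-8-methoxy-7-{[3-methyl-5,5-bis(4,4,5,5-tetramethyl-1,3,2-dioxaborolan-2-yl)pent-2-en-1-yl]oxy}coumarin; 9 ethyl 2-(bromomethyl)acrylate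
Product: 10 ethyl (4R,6E)-8-[(8-methoxy-2-oxo-2H-chromen-7-yl)oxy]-6-methyl-2-methylidene-4-(4,4,5,5-tetramethyl-1,3,2-dioxaborolan-2-yl)oct-6-enoate
Conditions: CuBr (10 mol %), H8-BINOL-derived phosphoramidite L* (12 mol %), LiOt-Bu (1.5 equiv), THF, 0 °C to rt, slow addition of 9
Reagents that add atoms: none
Why: tert-Butoxide adds to a boron of 8 and the chiral phosphoramidite–copper(I) complex takes over the alkyl group from only one of the two enantiotopic boryl groups; this B-to-Cu transmetalation is stereodetermining and gives a configurationally stable α-boryl alkylcopper. The copper species attacks the CH2= terminus of 9 (SN2′, formally addition–elimination on the acrylate), bromide leaves, and C5–C6 forms with the 2-substituted acrylate regenerated. The closest known reaction type is the copper/phosphoramidite-catalysed enantiotopic-group-selective allylation of 1,1-diborylalkanes with 2-substituted allyl bromides. No ring is closed. The only new stereocentre, C5 (R in 10, because both carbon arms outrank boron), is controlled by the ligand alone. Regiochemistry is no issue since both allyl termini of 9 are CH2 groups and SN2 and SN2′ give the same product, which is why the unsymmetrical arm 5 was attached first and without copper. Chemoselectivity rests on 9 being by far the best electrophile present (bromide on an acrylate against aryloxide on a trisubstituted olefin and an unactivated coumarin), and the reaction stops after one allylation because 10 has lost the second boron that made the C–B bond of 8 transferable. Slow addition of 9 keeps free tert-butoxide from consuming it.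

Step 6
Reactants: 10 ethyl (4R,6E)-8-[(8-methoxy-2-oxo-2H-chromen-7-yl)oxy]-6-methyl-2-methylidene-4-(4,4,5,5-tetramethyl-1,3,2-dioxaborolan-2-yl)oct-6-enoate
Product: 12 7-({(2E)-3-methyl-4-[(2R)-4-methylidene-5-oxooxolan-2-yl]but-2-en-1-yl}oxy)-8-methoxycoumarin, via hydroxy ester 11 (not isolated)
Conditions: NaBO3·4H2O, THF/H2O, rt; then PPTS (cat.), toluene, 40 °C
Reagents that add atoms: sodium perborate, [Na+].[O-]OB=O
Why: Oxidation of a secondary boronic ester (1,2-shift of C5 from boron to peroxide oxygen) proceeds with retention, so the configuration set in step 5 is copied into the C5–O bond; perborate is mild enough for the acrylate, the allyl aryl ether and the coumarin. The γ-hydroxy ester 11 then closes the butyrolactone by 5-exo-trig acyl substitution under weak acid, with loss of ethanol.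

Step 7
Reactants: 12 7-({(2E)-3-methyl-4-[(2R)-4-methylidene-5-oxooxolan-2-yl]but-2-en-1-yl}oxy)-8-methoxycoumarin
Product: 13 7-{[(2R,3R)-3-methyl-3-{[(2S)-4-methylidene-5-oxooxolan-2-yl]methyl}oxiran-2-yl]methoxy}-8-methoxycoumarin (target)
Conditions: D-fructose-derived Shi ketone (30 mol %), Oxone, K2CO3, borate/EDTA buffer (pH ca. 10.5), Bu4NHSO4 (cat.), MeCN/dimethoxymethane, 0 °C
Reagents that add atoms: potassium peroxymonosulfate (active part of Oxone), [K+].[O-]S(=O)(=O)OO
Why: Shi epoxidation: the electrophilic chiral dioxirane should react only with the one electron-rich olefin C2=C3, the exocyclic acrylate and the coumarin double bond being electron-poor. Oxygen transfer is syn, so the E geometry becomes the trans relation of C1 and C4, and the spiro transition state of the D-fructose-derived ketone gives the (R,R)-epoxide of E-trisubstituted olefins independently of remote C5. C5 is unchanged in space; its descriptor turns from R to S because C4 now outranks C6.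

## Compound list

1 | 7-hydroxy-8-methoxycoumarin | Oc1ccc2ccc(=O)oc2c1OC | starting material
2 | prenyl bromide (1-bromo-3-methylbut-2-ene) | CC(C)=CCBr | starting material
3 | 8-methoxy-7-(3-methylbut-2-enyloxy)coumarin | CC(C)=CCOc1ccc2ccc(=O)oc2c1OC | intermediate
4 | (E)-7-[(4-hydroxy-3-methylbut-2-en-1-yl)oxy]-8-methoxycoumarin | OC/C(C)=C/COc1ccc2ccc(=O)oc2c1OC | intermediate
5 | (E)-7-[(4-bromo-3-methylbut-2-en-1-yl)oxy]-8-methoxycoumarin | BrC/C(C)=C/COc1ccc2ccc(=O)oc2c1OC | intermediate
6 | bis(pinacolatoboryl)methane | C(B1OC(C)(C)C(C)(C)O1)B1OC(C)(C)C(C)(C)O1 | starting material
7 | lithiated bis(pinacolatoboryl)methane | [Li]C(B1OC(C)(C)C(C)(C)O1)B1OC(C)(C)C(C)(C)O1 | intermediate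
8 | (E)-8-methoxy-7-{[3-methyl-5,5-bis(4,4,5,5-tetramethyl-1,3,2-dioxaborolan-2-yl)pent-2-en-1-yl]oxy}coumarin | CC1(C)OB(OC1(C)C)C(C/C(C)=C/COc1ccc2ccc(=O)oc2c1OC)B1OC(C)(C)C(C)(C)O1 | intermediate
9 | ethyl 2-(bromomethyl)acrylate | C=C(CBr)C(=O)OCC | starting material
10 | ethyl (4R,6E)-8-[(8-methoxy-2-oxo-2H-chromen-7-yl)oxy]-6-methyl-2-methylidene-4-(4,4,5,5-tetramethyl-1,3,2-dioxaborolan-2-yl)oct-6-enoate | C=C(C[C@@H](C/C(C)=C/COc1ccc2ccc(=O)oc2c1OC)B1OC(C)(C)C(C)(C)O1)C(=O)OCC | intermediate
11 | ethyl (4R,6E)-4-hydroxy-8-[(8-methoxy-2-oxo-2H-chromen-7-yl)oxy]-6-methyl-2-methylideneoct-6-enoate | C=C(C[C@@H](C/C(C)=C/COc1ccc2ccc(=O)oc2c1OC)O)C(=O)OCC | intermediate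
12 | 7-({(2E)-3-methyl-4-[(2R)-4-methylidene-5-oxooxolan-2-yl]but-2-en-1-yl}oxy)-8-methoxycoumarin | C=C1C[C@@H](C/C(C)=C/COc2ccc3ccc(=O)oc3c2OC)OC1=O | intermediate
13 | 7-{[(2R,3R)-3-methyl-3-{[(2S)-4-methylidene-5-oxooxolan-2-yl]methyl}oxiran-2-yl]methoxy}-8-methoxycoumarin | C=C1C[C@@H](C[C@@]2(C)O[C@@H]2COc2ccc3ccc(=O)oc3c2OC)OC1=O | target

## Step count and least certain steps

Total step count: 7. Longest linear sequence: 7 steps (1 → 3 → 4 → 5 → 8 → 10 → 12 → 13). Compounds 2, 6 and 9 are purchased.

**Step 5 (key step).**
- Most likely failures:
  - Free tert-butoxide may attack the very electrophilic bromide 9 directly, using up base and electrophile.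
  - Discrimination of the two boryl groups may be weaker than hoped, because the substituent on C5 begins with a slim CH2.
  - The C5 organocopper may displace the aryloxide intramolecularly in an SN2′ sense (three-membered ring closure onto C3).
- Fallback with normal polarity: starting from 8, both C–B bonds are oxidised with sodium perborate to (E)-5-[(8-methoxy-2-oxo-2H-chromen-7-yl)oxy]-3-methylpent-3-enal F1. F1 is taken on crude and cold into a chromium-catalysed asymmetric Nozaki–Hiyama-type 2-(alkoxycarbonyl)allylation with 9 (chiral bis(oxazoline) ligand, Mn as terminal reductant). The route is rejoined at 11, which lactonises to 12 as in step 6.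

**Step 4.**
- Most likely failures: carbanion 7 may add to the coumarin (at the lactone carbonyl or in a conjugate sense), or it may act as a base and cause 1,4-elimination of HBr from 5.
- Fallback that brings the coumarin in after the carbanion chemistry:
  - 2-Methyl-2-vinyloxirane F2 (purchased) is opened with TiCl4 at low temperature to (E)-4-chloro-2-methylbut-2-en-1-ol F3.
  - An Appel reaction gives (E)-1-bromo-4-chloro-2-methylbut-2-ene F4.
  - Starting from 6, carbanion 7 displaces the better leaving group (bromide at C4) to give the chloro-gem-diboronate F5.
  - O-Alkylation of 1 with F5 (K2CO3, cat. NaI, acetone) comes back to the route at 8.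

**Step 7.**
- Most likely failures: oxygen transfer to an olefin deactivated by the allylic aryloxy group may be slow. The ketone catalyst would then decay, and the two lactones would be exposed for long to the basic buffer (hydrolysis, addition of peroxide to the acrylate). Facial selectivity may also be incomplete.
- Fallback with hydroxyl direction instead of a free dioxirane:
  - Step 6 is stopped before the acid treatment and 11 is isolated.
  - Its homoallylic C5–OH binds a vanadium or zirconium bishydroxamic acid catalyst (ligand antipode chosen for the (2R,3R) face, cumene hydroperoxide, toluene, 0 °C). This delivers oxygen to C2=C3 only and gives ethyl (4S)-4-hydroxy-5-[(2R,3R)-3-{[(8-methoxy-2-oxo-2H-chromen-7-yl)oxy]methyl}-2-methyloxiran-2-yl]-2-methylidenepentanoate F6.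
  - F6 closes on silica gel or with a trace of PPTS at room temperature to the lactone, rejoining the route at 13.

**Step 2.**
- Most likely failures: over-oxidation to the enal, incomplete conversion, and some oxidative loss of the allylic aryl ether.
- Fallback that forms the C–O bond to a pre-oxidised C5 unit instead of oxidising a C–H bond: starting from 1, palladium(0)-catalysed 1,4-addition of the phenol to 2-methyl-2-vinyloxirane (F2 of the step 4 fallback; Pd(PPh3)4 cat., THF, rt) should give 4 directly. Attack occurs at the unsubstituted terminus of the syn-π-allyl complex. No new compound is made.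

## Further compounds

F1 | step 5 | (E)-5-[(8-methoxy-2-oxo-2H-chromen-7-yl)oxy]-3-methylpent-3-enal | O=CC/C(C)=C/COc1ccc2ccc(=O)oc2c1OC
F2 | step 4 | 2-methyl-2-vinyloxirane (purchased, racemic) | C=CC1(C)CO1
F3 | step 4 | (E)-4-chloro-2-methylbut-2-en-1-ol | OC/C(C)=C/CCl
F4 | step 4 | (E)-1-bromo-4-chloro-2-methylbut-2-ene | BrC/C(C)=C/CCl
F5 | step 4 | 2,2'-[(3E)-5-chloro-3-methylpent-3-ene-1,1-diyl]bis(4,4,5,5-tetramethyl-1,3,2-dioxaborolane) | CC1(C)OB(OC1(C)C)C(C/C(C)=C/CCl)B1OC(C)(C)C(C)(C)O1
F6 | step 7 | ethyl (4S)-4-hydroxy-5-[(2R,3R)-3-{[(8-methoxy-2-oxo-2H-chromen-7-yl)oxy]methyl}-2-methyloxiran-2-yl]-2-methylidenepentanoate | C=C(C[C@@H](C[C@@]1(C)O[C@@H]1COc1ccc2ccc(=O)oc2c1OC)O)C(=O)OCC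
F0 | step 2 | none | none
A1 | alternative 1 | 2-[(2R,3R)-3-{[(8-methoxy-2-oxo-2H-chromen-7-yl)oxy]methyl}-2-methyloxiran-2-yl]acetaldehyde | O=CC[C@@]1(C)O[C@@H]1COc1ccc2ccc(=O)oc2c1OC
A2 | alternative 2 | (S)-epichlorohydrin | ClC[C@@H]1CO1
A3 | alternative 2 | (R)-1-(triisopropylsilyl)hepta-1,6-diyn-4-ol | CC(C)[Si](C#CC[C@@H](CC#C)O)(C(C)C)C(C)C
A4 | alternative 3 | (S)-5-(iodomethyl)-3-methylideneoxolan-2-one | C=C1C[C@@H](CI)OC1=O
A5 | alternative 3 | (E)-7-[(3-iodobut-2-en-1-yl)oxy]-8-methoxycoumarin | I/C(C)=C/COc1ccc2ccc(=O)oc2c1OC
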